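The pentasubstituted central benzene ring (C1 OMe, C2 H, C3 OH, C4 and C6 4-hydroxybenzyl, C5 2-phenylethyl) is treated as an aromatised cyclohexane-1,3-dione and cut at C5–C6 and C1–C2. One Michael–Claisen annulation joins a benzylmalonate (C6, C1) to an α-benzyl enone (C2–C5), closing the carbocycle with all three carbon arms and both oxygens already in place; because the C4 and C6 arms are identical, later mono-O-methylation has only one possible outcome. The enone partner, (E)-3-[4-(benzyloxy)benzyl]-6-phenylhex-3-en-2-one, is made regiospecifically by Horner–Wadsworth–Emmons olefination. Decarboxylation, enol etherification, dehydrogenation and debenzylation complete the route.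

Key step: step 4

Remark: the target has no stereocentre and no stereogenic double bond, so it is achiral and exists as one stereoisomer; the racemic, diastereomerically mixed ring intermediates are therefore of no consequence, since all their sp3 ring centres are lost on aromatisation.

Step 1
Reactants: 1 diethyl (2-oxopropyl)phosphonate; 2 4-(benzyloxy)benzyl chloride
Product: 3 diethyl {1-[4-(benzyloxy)phenyl]-3-oxobutan-2-yl}phosphonate (racemic)
Conditions: NaH, THF/DMF, 0 °C; then 2 (slight deficit), NaI (cat.), rt → 60 °C
Reagents that add atoms: none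
Why: SN2 C-alkylation of the sodium enolate of a β-ketophosphonate by an activated benzylic halide (iodide-catalysed) should place the arm on the only nucleophilic carbon, the one between P=O and C=O, and the small excess of 1 limits dialkylation.

Step 2
Reactants: 3 diethyl {1-[4-(benzyloxy)phenyl]-3-oxobutan-2-yl}phosphonate; 4 3-phenylpropanal
Product: 5 (E)-3-[4-(benzyloxy)benzyl]-6-phenylhex-3-en-2-one
Conditions: NaH, THF, 0 °C; then 4 added slowly, 0 °C → rt
Reagents that add atoms: none
Why: Horner–Wadsworth–Emmons olefination fixes the acetyl and benzyl groups on the carbon that carried phosphorus, so the branch regiochemistry is unambiguous; the (E)-isomer is expected to predominate, and any (Z)-isomer is equally usable because the alkene geometry disappears in step 4.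

Step 3
Reactants: 6 diethyl malonate; 2 4-(benzyloxy)benzyl chloride
Product: 7 diethyl 2-[4-(benzyloxy)benzyl]malonate
Conditions: NaH, 6 (2.5 equiv.), THF/DMF, 0 °C; then 2, rt
Reagents that add atoms: none
Why: Malonic ester alkylation with a reactive benzylic chloride; excess malonate suppresses dialkylation and the aprotic medium avoids solvolysis of the p-alkoxybenzyl chloride.

Step 4
Reactants: 5 (E)-3-[4-(benzyloxy)benzyl]-6-phenylhex-3-en-2-one; 7 diethyl 2-[4-(benzyloxy)benzyl]malonate
Product: 9 ethyl 1,3-bis[4-(benzyloxy)benzyl]-4,6-dioxo-2-(2-phenylethyl)cyclohexane-1-carboxylate (racemic diastereomer mixture), via Michael adduct 8 (not isolated)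
Conditions: NaOEt (1.2 equiv.), abs. EtOH, reflux, high concentration; then cold aq. HCl
Reagents that add atoms: none
Why: Ethoxide reversibly generates the tertiary carbanion of malonate 7, which adds in 1,4-fashion to the β-carbon of enone 5 (bond C5–C6) to give keto diester 8; after proton transfer the methyl-side ketone enolate attacks one ester carbonyl with loss of ethoxide (bond C1–C2). The closest known reaction type is the Michael–Claisen annulation of enones with malonic esters to 4-alkoxycarbonylcyclohexane-1,3-diones, the classical entry to dihydroresorcinols such as dimedone and the precursors of 5-alkylresorcinols, here extended to a 2-substituted malonate and an α-branched enone. The six-membered ring closes by a 6-(enolendo)-exo-trig acyl substitution, and the essentially irreversible deprotonation of the new 1,3-dione between its carbonyls by ethoxide is the thermodynamic sink that pulls the crowded, reversible conjugate addition forward. Three sp3 stereocentres arise (the quaternary ester carbon and the two neighbouring methines) but none is controlled and none needs to be, since decarboxylation and aromatisation remove them all. The step needs conjugate rather than carbonyl addition and closure from the methyl rather than the methine enolate: the soft, stabilised malonate anion adds reversibly so that only the 1,4-adduct can be drained by the Claisen step, and the methine enolate could at most form a strained four-membered ring whose reopening (ester migration) would lead to the same ring constitution because the two benzyl arms are identical.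

Step 5
Reactants: 9 ethyl 1,3-bis[4-(benzyloxy)benzyl]-4,6-dioxo-2-(2-phenylethyl)cyclohexane-1-carboxylate
Product: 11 4,6-bis[4-(benzyloxy)benzyl]-5-(2-phenylethyl)cyclohexane-1,3-dione (diastereomer mixture), via keto acid 10 (not isolated)
Conditions: KOH, EtOH/H2O, reflux; then aq. HCl to pH 1–2, 70 °C
Reagents that add atoms: none
Why: Saponification of the hindered ester, during which the dione is shielded from retro-Claisen cleavage as its delocalised enolate, followed by acidification should give β-keto acid 10, which loses CO2 on warming (ester hydrolysis–decarboxylation of a β-keto ester); the aryl benzyl ethers tolerate both media.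

Step 6
Reactants: 11 4,6-bis[4-(benzyloxy)benzyl]-5-(2-phenylethyl)cyclohexane-1,3-dione
Product: 12 4,6-bis[4-(benzyloxy)benzyl]-3-methoxy-5-(2-phenylethyl)cyclohex-2-en-1-one (diastereomer mixture)
Conditions: MeOH, HC(OMe)3, TsOH·H2O (cat.), rt → 40 °C
Reagents that add atoms: methanol, CO (trimethyl orthoformate, COC(OC)OC, serves as water scavenger and can equally deliver the methoxy group)
Why: Acid-catalysed enol etherification of a vinylogous acid, driven by the orthoformate; the two carbonyls of 11 are constitutionally equivalent, so only one constitutional mono-enol ether can form and the ring-carbon stereoisomers do not matter.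

Step 7
Reactants: 12 4,6-bis[4-(benzyloxy)benzyl]-3-methoxy-5-(2-phenylethyl)cyclohex-2-en-1-one
Product: 16 2,4-bis[4-(benzyloxy)benzyl]-5-methoxy-3-(2-phenylethyl)phenol, via selenide 13 (not isolated), via selenoxide 14 (not isolated), via cyclohexadienone 15 (not isolated)
Conditions: LDA, THF, −78 °C; PhSeCl, −78 °C; then 30% H2O2, pyridine, CH2Cl2, 0 °C → rt
Reagents that add atoms: none
Why: Kinetic α'-deprotonation of the vinylogous ester, selenenylation of the enolate and oxidation should trigger selenoxide syn-elimination (Reich–Sharpless dehydrogenation) to the cross-conjugated dienone 15, which tautomerises to the phenol; elimination toward the ring or toward the benzylic CH2 converges on the same arene after prototropic isomerisation.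

Step 8
Reactants: 16 2,4-bis[4-(benzyloxy)benzyl]-5-methoxy-3-(2-phenylethyl)phenol
Product: 17 2,4-bis(4-hydroxybenzyl)-5-methoxy-3-(2-phenylethyl)phenol (IN1158)
Conditions: H2 (1 atm), 10% Pd/C, EtOAc/EtOH, rt
Reagents that add atoms: none
Why: Catalytic hydrogenolysis of the two aryl benzyl ethers; nothing else in 16 is reducible under these conditions (the diarylmethane C–C bonds and the electron-rich ring are inert) and no stereocentre exists to be affected.

Compound list
1 | diethyl (2-oxopropyl)phosphonate | CC(=O)CP(=O)(OCC)OCC | starting material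
2 | 4-(benzyloxy)benzyl chloride | ClCc1ccc(OCc2ccccc2)cc1 | starting material
3 | diethyl {1-[4-(benzyloxy)phenyl]-3-oxobutan-2-yl}phosphonate (racemic) | CC(=O)C(Cc1ccc(OCc2ccccc2)cc1)P(=O)(OCC)OCC | intermediate
4 | 3-phenylpropanal | O=CCCc1ccccc1 | starting material
5 | (E)-3-[4-(benzyloxy)benzyl]-6-phenylhex-3-en-2-one | CC(=O)/C(Cc1ccc(OCc2ccccc2)cc1)=C/CCc1ccccc1 | intermediate
6 | diethyl malonate | CCOC(=O)CC(=O)OCC | starting material
7 | diethyl 2-[4-(benzyloxy)benzyl]malonate | CCOC(=O)C(Cc1ccc(OCc2ccccc2)cc1)C(=O)OCC | intermediate
8 | diethyl 2-[4-(benzyloxy)benzyl]-2-{2-[4-(benzyloxy)benzyl]-3-oxo-1-(2-phenylethyl)butyl}malonate (Michael adduct, diastereomer mixture) | CCOC(=O)C(Cc1ccc(OCc2ccccc2)cc1)(C(=O)OCC)C(CCc1ccccc1)C(Cc1ccc(OCc2ccccc2)cc1)C(C)=O | intermediate (not isolated)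
9 | ethyl 1,3-bis[4-(benzyloxy)benzyl]-4,6-dioxo-2-(2-phenylethyl)cyclohexane-1-carboxylate (racemic diastereomer mixture) | CCOC(=O)C1(Cc2ccc(OCc3ccccc3)cc2)C(=O)CC(=O)C(Cc2ccc(OCc3ccccc3)cc2)C1CCc1ccccc1 | intermediate
10 | 1,3-bis[4-(benzyloxy)benzyl]-4,6-dioxo-2-(2-phenylethyl)cyclohexane-1-carboxylic acid (diastereomer mixture) | OC(=O)C1(Cc2ccc(OCc3ccccc3)cc2)C(=O)CC(=O)C(Cc2ccc(OCc3ccccc3)cc2)C1CCc1ccccc1 | intermediate (not isolated)
11 | 4,6-bis[4-(benzyloxy)benzyl]-5-(2-phenylethyl)cyclohexane-1,3-dione (diastereomer mixture) | O=C1CC(=O)C(Cc2ccc(OCc3ccccc3)cc2)C(CCc2ccccc2)C1Cc1ccc(OCc2ccccc2)cc1 | intermediate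
12 | 4,6-bis[4-(benzyloxy)benzyl]-3-methoxy-5-(2-phenylethyl)cyclohex-2-en-1-one (diastereomer mixture) | COC1=CC(=O)C(Cc2ccc(OCc3ccccc3)cc2)C(CCc2ccccc2)C1Cc1ccc(OCc2ccccc2)cc1 | intermediate
13 | 4,6-bis[4-(benzyloxy)benzyl]-3-methoxy-5-(2-phenylethyl)-6-(phenylselanyl)cyclohex-2-en-1-one (diastereomer mixture) | COC1=CC(=O)C([Se]c2ccccc2)(Cc2ccc(OCc3ccccc3)cc2)C(CCc2ccccc2)C1Cc1ccc(OCc2ccccc2)cc1 | intermediate (not isolated)
14 | 4,6-bis[4-(benzyloxy)benzyl]-3-methoxy-5-(2-phenylethyl)-6-(phenylseleninyl)cyclohex-2-en-1-one (diastereomer mixture) | COC1=CC(=O)C([Se](=O)c2ccccc2)(Cc2ccc(OCc3ccccc3)cc2)C(CCc2ccccc2)C1Cc1ccc(OCc2ccccc2)cc1 | intermediate (not isolated)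
15 | 2,4-bis[4-(benzyloxy)benzyl]-5-methoxy-3-(2-phenylethyl)cyclohexa-2,5-dien-1-one (racemic) | COC1=CC(=O)C(Cc2ccc(OCc3ccccc3)cc2)=C(CCc2ccccc2)C1Cc1ccc(OCc2ccccc2)cc1 | intermediate (not isolated)
16 | 2,4-bis[4-(benzyloxy)benzyl]-5-methoxy-3-(2-phenylethyl)phenol | COc1cc(O)c(Cc2ccc(OCc3ccccc3)cc2)c(CCc2ccccc2)c1Cc1ccc(OCc2ccccc2)cc1 | intermediate
17 | 2,4-bis(4-hydroxybenzyl)-5-methoxy-3-(2-phenylethyl)phenol (IN1158) | COc1cc(O)c(Cc2ccc(O)cc2)c(CCc2ccccc2)c1Cc1ccc(O)cc1 | target

Total step count: 8. Longest linear sequence: 7 steps (steps 1, 2, 4, 5, 6, 7, 8); step 3 is the one-step side branch.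

Steps most likely to fail

1. Step 4. The conjugate addition that creates the quaternary carbon next to two methines may revert faster than the Claisen closure traps it, or the enone may be deconjugated by the alkoxide, so that the ring never forms. Fallback: setting out from 5 and 6, the same ring would be built with the unhindered parent malonate under the classical conditions (NaOEt, EtOH, reflux) to give ethyl 3-[4-(benzyloxy)benzyl]-4,6-dioxo-2-(2-phenylethyl)cyclohexane-1-carboxylate F1. Its dianion (LDA 2.2 equiv., THF/DMPU, −78 → 0 °C) would then be C-benzylated with 2 at the ester-bearing carbon, the last-formed and most nucleophilic site, and the route is rejoined at 9.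

2. Step 7. C-selenenylation at the hindered tertiary α'-carbon may be sluggish, and the very electron-rich phenol being formed may be oxidised or selenenylated by the selenium(IV)/peroxide by-products; selenium carried forward would also poison the palladium of step 8. Fallback: setting out from 12, the lithium enolate would be trapped on oxygen (LDA, TMSCl, THF, −78 °C) as {[2,4-bis[4-(benzyloxy)benzyl]-5-methoxy-3-(2-phenylethyl)cyclohexa-1,5-dien-1-yl]oxy}trimethylsilane F2, and Saegusa–Ito oxidation (Pd(OAc)2, MeCN, rt) would deliver dienone 15 and hence, after tautomerisation, 16, where the route is rejoined.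

3. Step 2. Olefination by the α-branched, hindered phosphonate anion may be slow enough that base-induced self-condensation of the enolisable aldehyde takes over. Fallback: setting out from 4, purchased 4-(4-hydroxyphenyl)butan-2-one F3 would be O-benzylated (BnBr, K2CO3, acetone, reflux) to 4-[4-(benzyloxy)phenyl]butan-2-one F4. F4, used in excess, would then be condensed with 4 under acid (dry HCl in AcOH, 0 °C → rt, then warming to dehydrate); enolisation toward the more substituted methylene directs the crossed aldol condensation to C3 of the ketone, and the route is rejoined at 5.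

Further compounds
F1 | step 4 | ethyl 3-[4-(benzyloxy)benzyl]-4,6-dioxo-2-(2-phenylethyl)cyclohexane-1-carboxylate | CCOC(=O)C1C(=O)CC(=O)C(Cc2ccc(OCc3ccccc3)cc2)C1CCc1ccccc1
F2 | step 7 | {[2,4-bis[4-(benzyloxy)benzyl]-5-methoxy-3-(2-phenylethyl)cyclohexa-1,5-dien-1-yl]oxy}trimethylsilane | COC1=CC(O[Si](C)(C)C)=C(Cc2ccc(OCc3ccccc3)cc2)C(CCc2ccccc2)C1Cc1ccc(OCc2ccccc2)cc1
F3 | step 2 | 4-(4-hydroxyphenyl)butan-2-one | CC(=O)CCc1ccc(O)cc1
F4 | step 2 | 4-[4-(benzyloxy)phenyl]butan-2-one | CC(=O)CCc1ccc(OCc2ccccc2)cc1
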